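In a one-step world each Sub that reacts takes one Rea with it, and I took the rate as first order in each and replaced the falling [Rea] by its mean over the run, halfway between charge and end.

| flask | Sub | Rea | remark | time |
|---|---|---|---|---|
| noon | 0.025 M | 0.055 M | run made earlier |  |
| winter | 0.038 M | 0.055 M | run made earlier |  |
| flask | 0.050 M | 0.0550 M |  | 8.0 h |

- noon (time / h: Sub / %, Prd / %): 0.417: 98.0, 1.8; 0.667: 96.1, 3.3; 1.33: 93.7, 6.7; 2.50: 87.7, 11.6; 5.00: 78.5, 20.8
- winter (time / h: Sub / %, Prd / %): 0.417: 98.1, 2.3; 1.33: 94.4, 7.0; 2.00: 90.5, 10.3; 3.00: 87.4, 13.6; 5.00: 79.6, 21.0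

(standard deviation of a reading: 0.5 percentage points)

1. part of the Sub that has reacted at 8.0 h
2. share of the unused Rea that is free and not bound as Rea.Byp, at 8.0 h

I divided the slope of ln[Sub] up to the last reading by that mean [Rea]. This gave 0.925 M⁻¹ h⁻¹ in the noon run and 0.893 M⁻¹ h⁻¹ in the winter run. Both runs held 0.055 M of Rea, so the order in Rea stayed my assumption. Their average, 0.909 M⁻¹ h⁻¹, I carried on as the mean-[Rea] constant, the slope of ln[Sub] per unit of mean [Rea].

In the flask Sub is the limiting reagent, so in this one-step world the Sub curve starts at a slope of 0.0500 h⁻¹ and its level is full conversion, with 0.00500 M of Rea over. That start slope held for 8.0 h gave 33.0%. This put the mean [Rea] at 0.0468 M, which gave 28.8%, then 0.0478 M and 29.4%. At that conversion the one-step slope came to 0.0259 h⁻¹, about half of its start. The exact second-order integral needs 0.927 M⁻¹ h⁻¹ for that conversion, so the mean errs high by 1.98% in the constant. On bound Rea the runs told me nothing.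

The forecast, below my reckoning, stood at 28.5% and 80%, and said “the free share is largely a guess”. The flask gave 27.1% and 74.9%.

    Sub + Rea → Byp + Prd (k = 2.70 × 10⁻⁴ M⁻¹ s⁻¹)
    Rea + Byp ⇌ Rea.Byp, settled at all times (K = 780 M⁻¹)
    Byp → Byp2 (k = 4.10 × 10⁻⁴ s⁻¹)

Run back through 0.909 M⁻¹ h⁻¹, the flask's 27.1% means a mean [Rea] of 0.0434 M, against my 0.0478 M, and at 8.00 h the flask held 0.0104 M of Rea.Byp. A neighbouring flask differs from the flask in its 0.14 M of Rea. The same reckoning put its mean [Rea] at 0.125 M and its conversion at 59.8%. That flask gave 56.4%, which through 0.909 M⁻¹ h⁻¹ means a mean [Rea] of 0.114 M, and at 8.00 h it held 0.0254 M of Rea.Byp.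

The earlier runs and the new flask stem from a simulated flask for substances that don't exist, noise included.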